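## Structural features

Ficucaricone C is achiral and has no stereocentre, so no two stereocentres stand next to each other. It consists of a 2,2-dimethyl-2H-chromene (benzene ring A fused along C4a–C8a to a pyran ring) and a para-disubstituted phenyl ring B, joined by a two-carbon 1,2-diketone chain from C6 of ring A to C1′ of ring B. Ring A is a fully differentiated phloroglucinol: the pyran oxygen O1 on C8a, OMe on C5 and a free OH on C7, with carbon substituents on C4a (the C4=C3 arm of the pyran) and C6 (the diketone), and only C8 left as CH. Ring B carries a 3-methylbut-2-enyl (prenyl) ether para to the bridge. The fragile groups are the aryl prenyl ether (acid, zerovalent palladium, electrophilic halogen, strong heating), the electron-rich C3=C4 bond of the chromene (acid, electrophiles, oxidants) and the 1,2-diketone with its ortho hydroxyl (base-induced benzilic-type rearrangement, hemiketal formation). The real difficulty is regiochemical and chemoselective: the acyl carbon must enter at C6, between OMe and OH, and not at the equally activated C8; the pyran must be fused on the methoxy side; and the bridge must reach the diketone oxidation level beside two C=C bonds. The key step uses the row C7–OH, C6–C, C5–OMe next to the fusion bond C4a–C8a. This is the pattern of a phenol assembled from a vinylketene (supplying C7, C8, C8a, C4a) and a 1-methoxyalkyne (supplying C5, C6), so ring A can be built around its substituents and the C6 substituent can arrive as a second alkyne, the diketone in masked form.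

## Logic of the disconnections

**23 ⇒ 22 ⇒ 21 ⇒ 20.** The two C=O bonds of the bridge are traced back to one C≡C bond, and the O7–H bond to an O7–acetyl bond. The cut is placed here because a diarylalkyne is inert to bases, organometallics and heat and carries both bridge carbons at a fixed position. The gain is that the sensitive diketone appears only two steps before the end. The demand is an oxygen transfer to the alkyne that spares the prenyl and chromene C=C bonds, with the C7 oxygen kept from closing onto the activated alkyne (hence 21), and a final ester cleavage mild enough for the diketone.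

**20 ⇒ 6 + 15 (key disconnection).** Ring A is dismantled by cutting C6–C7, C4a–C5 and C7–C8. This is where all regiochemical problems of the target meet: after the cut, C7 is an acyl chloride carbon, C8 a methyl group on the pyran, and C5/C6 the two carbons of a methoxyalkyne. The gain is one ring, three skeletal bonds and the complete substitution pattern of ring A in one operation, from two fragments of similar size. The demand is that the ketene generated from 6 reacts only with the methoxy-substituted triple bond of 15 and in one orientation. The four-membered intermediate is a spiro 4-alkenylcyclobutenone, with both alkenyl groups on the sp3 carbon; it must open and re-close through its exocyclic methylene.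

**6 ⇒ 5 ⇒ 4 ⇒ 1 + 2.** The C–Cl bond goes back to the acid, the acid to an allyl ester, and the pyran is cut at C4–C5 (condensation) and O1–C2 (oxa-6π closure). An allyl ester is used instead of a simple alkyl ester because the pyran is in equilibrium with an electrophilic dienone that hydroxide could degrade; the acid is therefore released under neutral palladium catalysis. The gain is a three-step arm from two cheap liquids. The demand is neutral conditions throughout: no hydroxide for the ester, no HCl for the chloride.

**15 ⇒ 11 + 12.** The central C(sp)–C(sp) bond of the diyne is cut. This separates the prenyloxyphenyl alkyne from a two-carbon methoxyacetylene unit that 12 delivers in the flask (through 13 and 14) without isolation of volatile methoxyacetylene. The demand is a copper-mediated coupling under basic, anhydrous conditions that an ynol ether tolerates, with homocoupling of 11 suppressed.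

**11 ⇒ 10 ⇒ 9 ⇒ 7 + 8.** The C–Br bond and the triple bond are traced to a dibromoalkene and then to an aldehyde (one-carbon homologation); the ether O–C bond is cut last. Building the bromoalkyne by elimination avoids any electrophilic bromine source next to the prenyl double bond. The demand is only that the early etherification is O-selective.

## Other disconnections considered

**Alternative 1:** The cut is at both aryl–carbonyl bonds of the bridge (C6–Ca and Cb–C1′, Ca being the carbonyl carbon on ring A), so that the two carbonyl carbons come from an oxalyl unit.
- **Forward key step:** the aryllithium A3 and then the lithiated chromene A4 add in turn to the two amide carbonyls of the diamide A2. The first tetrahedral adduct is stable and blocks double addition at one carbon; aqueous acid then releases the diketone A1. No ring is closed. A4 would come from deprotonation of the chromene A5 that Alternative 3 produces.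
- **In favour:** the diketone arrives at the correct oxidation level, so no alkyne has to be oxidised beside two alkenes (better than the chosen plan on this point). The reaction type is established for unsymmetrical 1,2-diaryl diketones (better on precedent). The assembly is fully convergent.
- **Against:** ring A must already exist with the right pattern, so the problem is passed on to the synthesis of A5. Lithiation of A5 must choose C6 (between OMe and the acetal oxygen) over C8 (between the acetal oxygen and O1), both doubly flanked. A4 is a di-ortho-substituted, hindered nucleophile. The final acetal cleavage needs acid beside an acid-sensitive 5,7-dioxygenated chromene and a prenyl ether.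
- **Comparison:** on structure, the chosen plan fixes the C5/C6/C7 pattern by the mechanism of ring formation, while Alternative 1 relies on directing groups on a finished ring. On mechanism, polar carbonyl additions are more predictable than the untested pericyclic cascade. On step economy, about eight to nine steps including A5 would be equal to or slightly better than the eleven of the chosen plan.

**Alternative 2:** The cut is at the Cb–C1′ bond, traced to a chalcone A7 in which ring B still sits on the β-carbon.
- **Forward key step:** Tl(NO3)3 (trivalent thallium) in methanol with HC(OMe)3 induces an oxidative 1,2-shift of the electron-rich aryl group from the β- to the α-carbon. HCl then closes a pyranone through O7 and removes the acetal protecting group, giving the isoflavone A6.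
- **In favour:** every step is classical flavonoid chemistry (better on precedent). The alkoxyphenyl group migrates readily. The temporary ring protects O7. The starting materials are simple aromatics.
- **Against:** the thallium salt is stoichiometric and toxic. The ring closed in the key step is not part of the target and has to be broken again with loss of one carbon, by ring opening and oxidation to the diketone A8. Alkenes cannot be present during the oxidation, which is why A6 carries a saturated pyran and a free phenol; this costs a selective late prenylation of one of two phenols and a dehydrogenation of the chroman beside a prenyl ether. The regiochemistry of the chroman on the acetophenone remains the classical C6/C8 problem.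
- **Comparison:** on structure, the chosen plan builds only rings that stay; Alternative 2 builds and destroys one. On mechanism, Alternative 2 is equal in having no stereochemical issue and better in certainty of the single steps. On step economy, about ten to twelve steps is equal to or worse than the chosen plan.

**Alternative 3:** The cut is at C4a–C4, C8a–O1 and O1–C2, that is, the pyran ring is removed from a finished ring A.
- **Forward key step:** CsF releases a 3-methoxyaryne from the silyl triflate A9. Its addition to the C=O bond of 2 gives a benzoxete, which opens to an ortho-quinone methide and closes by oxa-6π electrocyclisation to the chromene A5.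
- **In favour:** the methoxy group polarises the aryne so that oxygen adds at the carbon meta to OMe and carbon at the ortho carbon. This places 5-OMe and 7-OR unambiguously, equal to the chosen plan for that part of the regiochemistry. It forms three bonds and one ring with no stereocentre, the same count as the chosen key step. The reaction type is known (better on precedent), and it uses 2 as well.
- **Against:** A9 itself needs several steps. The quinone methide can be intercepted by a second aryne. The step does not deliver the C6 carbon, so the C6/C8 question returns in a later acylation, for example that of Alternative 1.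
- **Comparison:** on structure, the chosen key step sets the pyran fusion and the C5/C6/C7 row together; Alternative 3 sets only the first. On mechanism, both end in a 6π closure (oxa-6π there, all-carbon here), so they are equal in type, with Alternative 3 better documented. On step economy, combined with Alternative 1 it is equal to or slightly shorter than the chosen plan.

Key step: step 8

Remark on the chemistry: the ortho-hydroxy 1,2-diketone of the target may equilibrate with a cyclic hemiketal (a 2-aryl-2-hydroxybenzofuran-3-one); the open form of the target structure is taken as the compound to be made.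

## Route

Step 1
Reactants: 1 allyl acetoacetate (allyl 3-oxobutanoate); 2 3-methylbut-2-enal
Product: 4 allyl 2,2,6-trimethyl-2H-pyran-5-carboxylate, via allyl (2E)-2-acetyl-5-methylhexa-2,4-dienoate 3 (not isolated)
Conditions: piperidine (cat.), AcOH (cat.), CH2Cl2, 4 Å MS, rt
Reagents that add atoms: none
Why: Knoevenagel condensation gives the 1-oxatriene 3, which closes by oxa-6π electrocyclisation; the gem-dimethyl group on the new sp3 carbon and the ester on C5 hold the equilibrium on the 2H-pyran side, and the amine interconverts the E/Z isomers of 3 so that both drain into 4.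

Step 2
Reactants: 4 allyl 2,2,6-trimethyl-2H-pyran-5-carboxylate
Product: 5 2,2,6-trimethyl-2H-pyran-5-carboxylic acid
Conditions: Pd(PPh3)4 (cat.), morpholine, THF, rt; cold aq. citric acid work-up
Reagents that add atoms: none
Why: Tsuji–Trost deallylation: zerovalent palladium ionises the primary allyl ester and morpholine takes up the allyl group, so the acid is released without hydroxide, which could attack the ring-opened dienone valence isomer of the pyran.

Step 3
Reactants: 5 2,2,6-trimethyl-2H-pyran-5-carboxylic acid
Product: 6 2,2,6-trimethyl-2H-pyran-5-carbonyl chloride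
Conditions: 1-chloro-N,N,2-trimethylprop-1-en-1-amine, CH2Cl2, 0 °C to rt; used crude
Reagents that add atoms: 1-chloro-N,N,2-trimethylprop-1-en-1-amine, CC(C)=C(Cl)N(C)C
Why: Neutral acid chloride formation through an acyloxyiminium chloride; no HCl is released, which spares the enol ether and the tertiary allylic C2–O bond of the pyran.

Step 4
Reactants: 7 4-hydroxybenzaldehyde; 8 1-bromo-3-methylbut-2-ene (prenyl bromide)
Product: 9 4-(3-methylbut-2-enyloxy)benzaldehyde
Conditions: K2CO3, acetone, 56 °C
Reagents that add atoms: none
Why: Williamson etherification of the acidic para-formyl phenol; SN2 attack of the phenoxide at the primary allylic carbon is expected to give the O-alkylated product.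

Step 5
Reactants: 9 4-(3-methylbut-2-enyloxy)benzaldehyde
Product: 10 1-(2,2-dibromoethenyl)-4-(3-methylbut-2-enyloxy)benzene
Conditions: CBr4, PPh3, CH2Cl2, 0 °C
Reagents that add atoms: carbon tetrabromide, BrC(Br)(Br)Br
Why: First stage of the Corey–Fuchs sequence (Wittig-type dibromomethylenation by Ph3P=CBr2); the ylide does not react with the trisubstituted alkene or the aryl ether.

Step 6
Reactants: 10 1-(2,2-dibromoethenyl)-4-(3-methylbut-2-enyloxy)benzene
Product: 11 1-(bromoethynyl)-4-(3-methylbut-2-enyloxy)benzene
Conditions: DBU, DMSO, 15 °C to rt
Reagents that add atoms: none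
Why: Base-induced anti-elimination of HBr from the 1,1-dibromoalkene gives the 1-bromoalkyne; no electrophilic bromine source is used, so the prenyl double bond is not at risk.

Step 7
Reactants: 12 chloroacetaldehyde dimethyl acetal (2-chloro-1,1-dimethoxyethane); 11 1-(bromoethynyl)-4-(3-methylbut-2-enyloxy)benzene
Product: 15 1-(4-methoxybuta-1,3-diyn-1-yl)-4-(3-methylbut-2-enyloxy)benzene, via lithium methoxyacetylide 13 (not isolated), via (methoxyethynyl)copper 14 (not isolated)
Conditions: 12, LiNEt2 (3 equiv), THF, 0 °C; CuI, −20 °C; then 11, pyridine, −20 °C to rt; chromatography on Et3N-deactivated silica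
Reagents that add atoms: none
Why: Two eliminations (MeOH, then HCl) and a deprotonation turn 12 into the acetylide 13 without isolation of volatile methoxyacetylene; transmetalation to copper and a Cadiot–Chodkiewicz-type coupling of 14 with the 1-bromoalkyne form the C(sp)–C(sp) bond under basic conditions that an ynol ether tolerates.

Step 8
Reactants: 6 2,2,6-trimethyl-2H-pyran-5-carbonyl chloride; 15 1-(4-methoxybuta-1,3-diyn-1-yl)-4-(3-methylbut-2-enyloxy)benzene
Product: 20 5-methoxy-2,2-dimethyl-6-{[4-(3-methylbut-2-enyloxy)phenyl]ethynyl}-2H-chromen-7-ol, via pyranylidene vinylketene 16 (not isolated), via spirocyclobutenone 17 (not isolated), via dienylketene 18 (not isolated), via 8H-chromen-7-one tautomer 19 (not isolated)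
Conditions: Et3N (2 equiv), toluene, slow addition of 6, 25 °C; aq. NaHCO3 wash; then toluene, 90 °C
Reagents that add atoms: none
Why: Proposed new method: Et3N should convert 6 into its acylammonium salt and, because C5 carries no hydrogen, remove a proton from the C6 methyl group (vinylogous dehydrochlorination) to give the cross-conjugated vinylketene 16; the electron-rich β-carbon of the ynol ether of 15 then attacks the ketene carbonyl carbon (future C7) and the resulting enolate closes on the methoxy-bearing carbon, a stepwise polar [2+2] addition that forms C6–C7 and C4a–C5 and gives the racemic spiro 4-alkenylcyclobutenone 17. On heating, 17 should open by conrotatory 4π electrocyclic cleavage of the old C7–C4a bond to the dienylketene 18, and ring A then closes by a thermally allowed disrotatory 6π electrocyclisation between the ketene carbon and the exocyclic methylene (C7–C8), after which the dienone 19 tautomerises irreversibly to the phenol 20. The closest known reaction type is the Danheiser benzannulation of vinylketenes (from cyclobutenones or by Wolff rearrangement) with alkoxy- and siloxyalkynes, supported by the known capture of acid-chloride-derived ketenes by alkoxyalkynes to give 3-alkoxycyclobutenones and by the known 1,4-dehydrochlorination of enoyl chlorides to vinylketenes; new are the pyran-bound vinylketene and the 1-methoxy-1,3-diyne partner. No stereocentre appears in 20, since the spiro centre of 17 is destroyed in the ring opening. The step needs site selectivity between the two triple bonds and one orientation of the [2+2] addition, and both follow from the methoxy group, which makes only the terminal alkyne nucleophilic and places the nucleophilic carbon remote from oxygen, so that C7 receives OH and C5 keeps OMe. Of the two alkenes on the spiro carbon only the exocyclic methylene can take part in the 6π closure, because closure onto C3=C4 would demand an anti-Bredt bridged ring; an isomer of 18 with the wrong geometry should therefore return to 17 and be recycled. Carrying out the [2+2] stage at 25 °C and washing out the salts before heating keeps acylating species away from 20, whose phenol would otherwise be esterified.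

Step 9
Reactants: 20 5-methoxy-2,2-dimethyl-6-{[4-(3-methylbut-2-enyloxy)phenyl]ethynyl}-2H-chromen-7-ol
Product: 21 5-methoxy-2,2-dimethyl-6-{[4-(3-methylbut-2-enyloxy)phenyl]ethynyl}-2H-chromen-7-yl acetate
Conditions: Ac2O, Et3N, DMAP (cat.), CH2Cl2, 0 °C
Reagents that add atoms: acetic anhydride, CC(=O)OC(C)=O
Why: O-Acetylation of the phenol; the ester removes the nucleophilic ortho oxygen that would otherwise close onto the metal-activated alkyne to give a benzofuran in the next step.

Step 10
Reactants: 21 5-methoxy-2,2-dimethyl-6-{[4-(3-methylbut-2-enyloxy)phenyl]ethynyl}-2H-chromen-7-yl acetate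
Product: 22 5-methoxy-2,2-dimethyl-6-{2-[4-(3-methylbut-2-enyloxy)phenyl]-2-oxoacetyl}-2H-chromen-7-yl acetate
Conditions: PdI2 (cat.), DMSO, 140 °C
Reagents that add atoms: dimethyl sulfoxide, CS(C)=O
Why: Divalent palladium activates the diarylalkyne for attack by the sulfoxide oxygen, and two Kornblum-type oxygen transfers (each releasing Me2S) give the 1,2-diketone; DMSO does not oxidise isolated or styrenic C=C bonds, so the prenyl and chromene alkenes are expected to survive.

Step 11
Reactants: 22 5-methoxy-2,2-dimethyl-6-{2-[4-(3-methylbut-2-enyloxy)phenyl]-2-oxoacetyl}-2H-chromen-7-yl acetate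
Product: 23 Ficucaricone C, 1-(7-hydroxy-5-methoxy-2,2-dimethyl-2H-chromen-6-yl)-2-[4-(3-methylbut-2-enyloxy)phenyl]ethane-1,2-dione
Conditions: K2CO3 (0.5 equiv), MeOH, 0 °C; pH 5 buffer quench
Reagents that add atoms: none
Why: Methanolysis (transesterification) of the aryl acetate, which is much faster than attack on an aryl ketone; low temperature and short contact are meant to avoid a benzilic-acid-type rearrangement of the 1,2-diketone.

## Compound list

1 | allyl acetoacetate (allyl 3-oxobutanoate) | CC(=O)CC(=O)OCC=C | starting material
2 | 3-methylbut-2-enal | CC(C)=CC=O | starting material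
3 | allyl (2E)-2-acetyl-5-methylhexa-2,4-dienoate | CC(=O)/C(C(=O)OCC=C)=C\C=C(C)C | intermediate (not isolated)
4 | allyl 2,2,6-trimethyl-2H-pyran-5-carboxylate | CC1=C(C(=O)OCC=C)C=CC(C)(C)O1 | intermediate
5 | 2,2,6-trimethyl-2H-pyran-5-carboxylic acid | CC1=C(C(=O)O)C=CC(C)(C)O1 | intermediate
6 | 2,2,6-trimethyl-2H-pyran-5-carbonyl chloride | CC1=C(C(=O)Cl)C=CC(C)(C)O1 | intermediate
7 | 4-hydroxybenzaldehyde | O=Cc1ccc(O)cc1 | starting material
8 | 1-bromo-3-methylbut-2-ene (prenyl bromide) | CC(C)=CCBr | starting material
9 | 4-(3-methylbut-2-enyloxy)benzaldehyde | CC(C)=CCOc1ccc(C=O)cc1 | intermediate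
10 | 1-(2,2-dibromoethenyl)-4-(3-methylbut-2-enyloxy)benzene | CC(C)=CCOc1ccc(C=C(Br)Br)cc1 | intermediate
11 | 1-(bromoethynyl)-4-(3-methylbut-2-enyloxy)benzene | CC(C)=CCOc1ccc(C#CBr)cc1 | intermediate
12 | chloroacetaldehyde dimethyl acetal (2-chloro-1,1-dimethoxyethane) | COC(CCl)OC | starting material
13 | lithium methoxyacetylide | [Li]C#COC | intermediate (not isolated)
14 | (methoxyethynyl)copper | [Cu]C#COC | intermediate (not isolated)
15 | 1-(4-methoxybuta-1,3-diyn-1-yl)-4-(3-methylbut-2-enyloxy)benzene | COC#CC#Cc1ccc(OCC=C(C)C)cc1 | intermediate
16 | 2,2-dimethyl-6-methylidene-5-(oxomethylidene)-5,6-dihydro-2H-pyran (vinylketene) | C=C1OC(C)(C)C=CC1=C=O | intermediate (not isolated)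
17 | 3-methoxy-7,7-dimethyl-5-methylidene-2-{[4-(3-methylbut-2-enyloxy)phenyl]ethynyl}-6-oxaspiro[3.5]nona-2,8-dien-1-one (racemic) | COC1=C(C#Cc2ccc(OCC=C(C)C)cc2)C(=O)C13C(=C)OC(C)(C)C=C3 | intermediate (not isolated)
18 | (3E)-3-(2,2-dimethyl-6-methylidene-2H-pyran-5(6H)-ylidene)-3-methoxy-2-{[4-(3-methylbut-2-enyloxy)phenyl]ethynyl}prop-1-en-1-one (dienylketene) | O=C=C(C#Cc1ccc(OCC=C(C)C)cc1)/C(OC)=C2\C(=C)OC(C)(C)C=C2 | intermediate (not isolated)
19 | 5-methoxy-2,2-dimethyl-6-{[4-(3-methylbut-2-enyloxy)phenyl]ethynyl}-2H-chromen-7(8H)-one | COC1=C(C#Cc2ccc(OCC=C(C)C)cc2)C(=O)CC2=C1C=CC(C)(C)O2 | intermediate (not isolated)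
20 | 5-methoxy-2,2-dimethyl-6-{[4-(3-methylbut-2-enyloxy)phenyl]ethynyl}-2H-chromen-7-ol | COc1c2c(cc(O)c1C#Cc1ccc(OCC=C(C)C)cc1)OC(C)(C)C=C2 | intermediate
21 | 5-methoxy-2,2-dimethyl-6-{[4-(3-methylbut-2-enyloxy)phenyl]ethynyl}-2H-chromen-7-yl acetate | COc1c2c(cc(OC(C)=O)c1C#Cc1ccc(OCC=C(C)C)cc1)OC(C)(C)C=C2 | intermediate
22 | 5-methoxy-2,2-dimethyl-6-{2-[4-(3-methylbut-2-enyloxy)phenyl]-2-oxoacetyl}-2H-chromen-7-yl acetate | COc1c2c(cc(OC(C)=O)c1C(=O)C(=O)c1ccc(OCC=C(C)C)cc1)OC(C)(C)C=C2 | intermediate
23 | Ficucaricone C, 1-(7-hydroxy-5-methoxy-2,2-dimethyl-2H-chromen-6-yl)-2-[4-(3-methylbut-2-enyloxy)phenyl]ethane-1,2-dione | COc1c2c(cc(O)c1C(=O)C(=O)c1ccc(OCC=C(C)C)cc1)OC(C)(C)C=C2 | target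

## Step count and least certain steps

Total step count: 11. Longest linear sequence: 8 steps (steps 4 to 11, from 7); the pyran arm (steps 1 to 3) joins at step 8.

**Step 8 (key step, proposed new method).**
- **What may go wrong:** the vinylketene 16 may be consumed by dimerisation or by re-addition of chloride or amine before it is captured, because the ynol ether of 15 is conjugated to a second alkyne and is a weaker nucleophile than a simple alkoxyalkyne. A [4+2] addition (ketene carbon and methylene terminus as diene ends) would place the hydroxyl next to C4a. If heating starts while acylating species remain, O-acylation of the product phenol would follow.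
- **Fallback (known reactions only), setting out from 10 and returning at 21:** commercial 2,4-dihydroxy-6-methoxybenzaldehyde is protected at its non-chelated 4-OH (MOMCl, i-Pr2NEt) to give 2-hydroxy-6-methoxy-4-(methoxymethoxy)benzaldehyde F1. Addition of 2-methylprop-1-enylmagnesium bromide (2.2 equiv) gives 2-(1-hydroxy-3-methylbut-2-en-1-yl)-3-methoxy-5-(methoxymethoxy)phenol F2. Its dehydration on gentle warming passes through an ortho-quinone methide that closes by oxa-6π electrocyclisation to the chromene A5, with the pyran fixed by the position of the former aldehyde. Ortho-lithiation between the OMe and the acetal oxygen (n-BuLi, THF, 0 °C) and quenching with I2 would give 6-iodo-5-methoxy-7-(methoxymethoxy)-2,2-dimethyl-2H-chromene F3; the site of lithiation (C6 versus C8) is the point to be checked. Aprotic acetal cleavage (ZnBr2, n-PrSH) gives 6-iodo-5-methoxy-2,2-dimethyl-2H-chromen-7-ol F4, and acetylation gives 6-iodo-5-methoxy-2,2-dimethyl-2H-chromen-7-yl acetate F5. In parallel, 10 is converted by the second Corey–Fuchs stage (n-BuLi, 2 equiv, −78 °C; NH4Cl) into 1-ethynyl-4-(3-methylbut-2-enyloxy)benzene F6. Sonogashira coupling of F5 with F6 (Pd(PPh3)2Cl2, CuI, Et3N, THF) then gives 21.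

**Step 7.** The coupling type is established for copper acetylides; its use with an alkoxyacetylide is the uncertain extension.
- **What may go wrong:** halogen–metal exchange between 14 (or residual 13) and 11, leading to homocoupling, and loss of the methoxyalkyne terminus by addition of amine or methoxide or by hydration during purification.
- **Fallback, setting out from 12 (through 13) and 8 and returning at 15:** 13 is transmetalated with ZnCl2 to chloro(methoxyethynyl)zinc F7 and coupled (Pd(PPh3)4) at the C–I bond of (E)-1-chloro-2-iodoethene to give (E)-1-chloro-4-methoxybut-1-en-3-yne F8. LiN(i-Pr)2 (2 equiv) eliminates HCl and deprotonates the new terminal alkyne, and ZnBr2 gives bromo(4-methoxybuta-1,3-diyn-1-yl)zinc F9. Negishi coupling with 1-iodo-4-(3-methylbut-2-enyloxy)benzene F10 (from 4-iodophenol, 8 and K2CO3) then gives 15. Both C–C bonds are made by C(sp)–C(sp2) couplings, which lack the exchange pathway of a bromoalkyne.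

**Step 10.**
- **What may go wrong:** loss of the prenyl group by thermal or palladium-mediated ionisation of the allylic C–O bond at 140 °C; degradation of the electron-rich chromene by traces of HI; or cycloisomerisation of the alkyne onto the C5 methoxy oxygen with iodide-assisted demethylation.
- **Fallback, setting out from 21 and returning at 22:** hydration of the alkyne with trivalent gold (NaAuCl4 cat., aqueous MeOH, 60 °C) should give 5-methoxy-2,2-dimethyl-6-{2-[4-(3-methylbut-2-enyloxy)phenyl]acetyl}-2H-chromen-7-yl acetate F11 and/or its regioisomer 5-methoxy-2,2-dimethyl-6-{2-[4-(3-methylbut-2-enyloxy)phenyl]-2-oxoethyl}-2H-chromen-7-yl acetate F12. The neighbouring acetate carbonyl is expected to favour F11, but either isomer serves. Aerobic oxidation of the doubly activated benzylic CH2 (DABCO, air, DMF, 80 °C) should convert both into 22 at a much lower temperature and without iodide.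

**Step 2.**
- **What may go wrong:** ionisation of the tertiary allylic C2–O bond of the pyran by zerovalent palladium, amine addition to the ring-opened dienone, or degradation of the free acid on acidification and handling.
- **Fallback, setting out from 2 and returning at 6 (the free acid is bypassed):** methyl acetoacetate and 2 give, under the conditions of step 1, methyl 2,2,6-trimethyl-2H-pyran-5-carboxylate F13. Anhydrous cleavage with KOSiMe3 in THF gives potassium 2,2,6-trimethyl-2H-pyran-5-carboxylate F14, and (COCl)2 in CH2Cl2 at 0 °C converts the dry salt directly into 6 without free HCl.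

## Further compounds

F1 | step 8 | 2-hydroxy-6-methoxy-4-(methoxymethoxy)benzaldehyde | COCOc1cc(O)c(C=O)c(OC)c1
F2 | step 8 | 2-(1-hydroxy-3-methylbut-2-en-1-yl)-3-methoxy-5-(methoxymethoxy)phenol (racemic) | COCOc1cc(O)c(C(O)C=C(C)C)c(OC)c1
F3 | step 8 | 6-iodo-5-methoxy-7-(methoxymethoxy)-2,2-dimethyl-2H-chromene | COc1c2c(cc(OCOC)c1I)OC(C)(C)C=C2
F4 | step 8 | 6-iodo-5-methoxy-2,2-dimethyl-2H-chromen-7-ol | COc1c2c(cc(O)c1I)OC(C)(C)C=C2
F5 | step 8 | 6-iodo-5-methoxy-2,2-dimethyl-2H-chromen-7-yl acetate | COc1c2c(cc(OC(C)=O)c1I)OC(C)(C)C=C2
F6 | step 8 | 1-ethynyl-4-(3-methylbut-2-enyloxy)benzene | CC(C)=CCOc1ccc(C#C)cc1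
F7 | step 7 | chloro(methoxyethynyl)zinc | COC#C[Zn]Cl
F8 | step 7 | (E)-1-chloro-4-methoxybut-1-en-3-yne | COC#C/C=C/Cl
F9 | step 7 | bromo(4-methoxybuta-1,3-diyn-1-yl)zinc | COC#CC#C[Zn]Br
F10 | step 7 | 1-iodo-4-(3-methylbut-2-enyloxy)benzene | CC(C)=CCOc1ccc(I)cc1
F11 | step 10 | 5-methoxy-2,2-dimethyl-6-{2-[4-(3-methylbut-2-enyloxy)phenyl]acetyl}-2H-chromen-7-yl acetate | COc1c2c(cc(OC(C)=O)c1C(=O)Cc1ccc(OCC=C(C)C)cc1)OC(C)(C)C=C2
F12 | step 10 | 5-methoxy-2,2-dimethyl-6-{2-[4-(3-methylbut-2-enyloxy)phenyl]-2-oxoethyl}-2H-chromen-7-yl acetate | COc1c2c(cc(OC(C)=O)c1CC(=O)c1ccc(OCC=C(C)C)cc1)OC(C)(C)C=C2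
F13 | step 2 | methyl 2,2,6-trimethyl-2H-pyran-5-carboxylate | CC1=C(C(=O)OC)C=CC(C)(C)O1
F14 | step 2 | potassium 2,2,6-trimethyl-2H-pyran-5-carboxylate | CC1=C(C(=O)[O-])C=CC(C)(C)O1.[K+]
A1 | alternative 1 | 7-O-methoxymethyl Ficucaricone C, 1-[5-methoxy-7-(methoxymethoxy)-2,2-dimethyl-2H-chromen-6-yl]-2-[4-(3-methylbut-2-enyloxy)phenyl]ethane-1,2-dione | COc1c2c(cc(OCOC)c1C(=O)C(=O)c1ccc(OCC=C(C)C)cc1)OC(C)(C)C=C2
A2 | alternative 1 | 1,4-dimethylpiperazine-2,3-dione | CN1CCN(C)C(=O)C1=O
A3 | alternative 1 | [4-(3-methylbut-2-enyloxy)phenyl]lithium | [Li]c1ccc(OCC=C(C)C)cc1
A4 | alternative 1 | [5-methoxy-7-(methoxymethoxy)-2,2-dimethyl-2H-chromen-6-yl]lithium | COc1c2c(cc(OCOC)c1[Li])OC(C)(C)C=C2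
A5 | alternative 3 | 5-methoxy-7-(methoxymethoxy)-2,2-dimethyl-2H-chromene | COc1cc(OCOC)cc2OC(C)(C)C=Cc12
A6 | alternative 2 | 3-(4-hydroxyphenyl)-5-methoxy-8,8-dimethyl-7,8-dihydro-6H-pyrano[3,2-g]chromen-4-one | COc1c2c(cc3occ(-c4ccc(O)cc4)c(=O)c13)OC(C)(C)CC2
A7 | alternative 2 | (E)-1-(7-hydroxy-5-methoxy-2,2-dimethyl-3,4-dihydro-2H-chromen-6-yl)-3-[4-(methoxymethoxy)phenyl]prop-2-en-1-one | COc1c2c(cc(O)c1C(=O)/C=C/c1ccc(OCOC)cc1)OC(C)(C)CC2
A8 | alternative 2 | 1-(7-hydroxy-5-methoxy-2,2-dimethyl-3,4-dihydro-2H-chromen-6-yl)-2-(4-hydroxyphenyl)ethane-1,2-dione | COc1c2c(cc(O)c1C(=O)C(=O)c1ccc(O)cc1)OC(C)(C)CC2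
A9 | alternative 3 | 2-methoxy-4-(methoxymethoxy)-6-(trimethylsilyl)phenyl trifluoromethanesulfonate | COc1cc(OCOC)cc([Si](C)(C)C)c1OS(=O)(=O)C(F)(F)F
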